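In a closed, stirred vessel at constant temperature, D turns one J into G and starts a living end Z. Z then adds further J to G, and Q may turn Z into X.

| flask | J | Q | D | remark | time |
|---|---|---|---|---|---|
| delta | 0.10 M | 0.015 M | 2 mM | run made earlier |  |
| dusk | 0.10 M | 0.0100 M | 2.0 mM |  | 12 min |
| dawn | 0.10 M | 0.0100 M | 2.6 mM |  | 12 min |

delta run (percent of the J charged)

| time / min | J / % | G / % |
|---|---|---|
| 0.833 | 95.3 | 3.6 |
| 1.50 | 94.1 | 6.4 |
| 2.50 | 91.9 | 7.5 |
| 3.00 | 90.2 | 10.6 |
| 4.00 | 90.0 | 13.0 |

(scatter of a reading: 1 percentage point)

- steps thought possible: J + D -> Z + G; Z + Q -> X; J + Z -> G + Z
- no earlier run changes the charge of Q; that part of a forecast is a guess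

- which of these there is most of at the end, counted by the J in it, dusk (G / J)
- which of these there is most of at the end, counted by the J in it, dawn (G / J)
- the largest of these amounts at the end, in percent of the J charged, dusk
- the largest of these amounts at the end, in percent of the J charged, dawn

We write j for the fraction of the charged J still free, and d for the charge of D as a fraction of the charge of J, which is 2.00 % in delta. The delta readings scatter, so we average J lost and G gained, and at 4.00 min this gives a conversion of 11.5 %. The plain estimate stretches that in proportion to 12 min and gives j = 65.5 % for dusk.

But D spends one J per D, and if this happens at the start, that part of the conversion does not repeat. So we solve both ends and join them. At the early end, j drops at once to the charge less d. At the late end, the ends stay at d and j decays exponentially, the pseudo-first-order picture, at a rate s times d. Read from delta, the burn rate s is 1.27 /min: the fall of ln j per minute for each unit of d. That reading then puts the conversion in delta at 0.833 min at 4.05 %, and the average read there, which s did not use, is 4.15 %.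

The objection is that Q may remove ends, which would make s sag. In delta, the average conversion read at 2.50 min is 7.80 %, so ln j falls at 0.0233 /min from 0.833 min up to that time and at 0.0273 /min afterwards, and no sag shows in these readings. With a scatter of 1 percentage point, though, this reading is weak, and the new charge of Q remains a guess. We carry no decay and reckon j = 72.2 % for dusk and 65.4 % for dawn.

The forecast says J at 77 % for dusk and J at 72 % for dawn, higher than our figures. It holds that “The decay rate of living ends is poorly fixed” and lets the ends decay.

The flasks give J at 70.2 % in dusk and 63.1 % in dawn, above G in each, against our 72.2 % and 65.4 %.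

J + D → Z + G (k = 0.510 /M/s); Z + Q → X (k = 0.0260 /M/s); J + Z → G + Z, rate k3*[Z]*[J] (k = 0.260 /M/s) In dusk at 12.0 min, Z still stands at 83.6 % of the D charged. We now use s on a neighbour of dusk charged with 0.0080 M of D, where d is 8.00 %. It reckons j = 27.1 %, and that flask holds 24.2 % of J.

Readings and results are calculated for an exercise; scatter was added.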